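**Strategy.** The 1,2-dioxane (O1–O2–C3–C4–C5–C6) is disconnected at C4–C5, exploiting that C5 is a bare CH2 between quaternary C6 and the stereocentre C4. Quaternary C6 then comes from an enantiopure 2,2-disubstituted epoxide: perhydrolysis puts O–O on C6 with inversion and leaves the epoxide CH2 as C5. An enantioselective oxa-Michael addition of this hydroperoxide to a dienal sets C3 and gives an acyclic peroxide in which C4 is the β-carbon of an acrylate. The key step closes the ring by 6-exo attack of the C5 radical on C4; a chair relays C3 to C4 (trans). The activating carboxyl on the future C4 methyl is finally removed by decarboxylation.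

Key step: step 11

Remark: ring atoms are numbered O1, O2, C3 (bears CH2CO2Me), C4 (bears CH3), C5, C6 (quaternary), and the side chain C7 to C12; compounds 1, 5, 10 and 11 are taken as commercial, which is an assumption for 11.

Step 1
Reactants: 1 (S)-2-methylglycidol
Product: 2 (R)-2-methylpent-4-yne-1,2-diol
Conditions: LiC≡CH·H2N(CH2)2NH2 (3 equiv), DMSO, rt
Reagents that add atoms: lithium acetylide ethylenediamine complex [Li+].[C-]#C.NCCN
Why: SN2 opening of the epoxide at its unsubstituted carbon by acetylide leaves the stereocentre of 1 untouched, and the only side equilibrium of the alkoxide, a Payne shift, is degenerate and returns the same enantiomer.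

Step 2
Reactants: 2 (R)-2-methylpent-4-yne-1,2-diol
Product: 4 (2R,4E)-5-iodo-2,4-dimethylpent-4-ene-1,2-diol, via alkenylalane 3 (not isolated)
Conditions: AlMe3 (5 equiv), Cp2ZrCl2, CH2Cl2, 0 °C to rt; then I2, THF, −30 °C
Reagents that add atoms: trimethylaluminium C[Al](C)C; iodine II
Why: Negishi zirconium-catalysed methylalumination adds CH3 and aluminium syn across the terminal alkyne with methyl on the internal carbon, and iodinolysis of the C–Al bond with retention should give the E-trisubstituted vinyl iodide.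

Step 3
Reactants: 4 (2R,4E)-5-iodo-2,4-dimethylpent-4-ene-1,2-diol; 5 [(E)-3-phenylprop-1-en-1-yl]boronic acid
Product: 6 (2R,4E,6E)-2,4-dimethyl-8-phenylocta-4,6-diene-1,2-diol
Conditions: Pd(PPh3)4 (cat.), K3PO4, THF–H2O, 45 °C
Reagents that add atoms: none
Why: Suzuki–Miyaura coupling of two sp2 partners proceeds with retention of both alkene geometries and should give the (4E,6E)-diene without touching the diol.

Step 4
Reactants: 6 (2R,4E,6E)-2,4-dimethyl-8-phenylocta-4,6-diene-1,2-diol
Product: 8 (R)-2-methyl-2-[(2E,4E)-2-methyl-6-phenylhexa-2,4-dien-1-yl]oxirane, via primary tosylate 7 (not isolated)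
Conditions: NaH, N-tosylimidazole, THF, 0 °C to rt
Reagents that add atoms: none
Why: Selective sulfonylation of the primary alkoxide followed by intramolecular Williamson closure by the tertiary alkoxide forms the epoxide without breaking the C–O bond at the stereocentre (retention).

Step 5
Reactants: 8 (R)-2-methyl-2-[(2E,4E)-2-methyl-6-phenylhexa-2,4-dien-1-yl]oxirane
Product: 9 (2S,4E,6E)-2-hydroperoxy-2,4-dimethyl-8-phenylocta-4,6-dien-1-ol
Conditions: H2O2 (anhydrous, in Et2O, excess), H3PMo12O40 (cat.), rt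
Reagents that add atoms: hydrogen peroxide OO
Why: Acid-catalysed perhydrolysis of a 2,2-disubstituted epoxide (phosphomolybdic acid method) opens at the tertiary carbon by backside attack of H2O2, so C6 should be inverted to the S-configured tertiary hydroperoxide while the epoxide CH2 remains as the C5 carbinol.

Step 6
Reactants: 10 (E)-4,4-dimethoxybut-2-enal; 11 prop-2-en-1-yl (triphenylphosphoranylidene)acetate
Product: 12 prop-2-en-1-yl (2E,4E)-6,6-dimethoxyhexa-2,4-dienoate
Conditions: CH2Cl2, rt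
Reagents that add atoms: none
Why: Wittig olefination with a stabilised ylide should give the new alkene E and leave the acetal intact.

Step 7
Reactants: 12 prop-2-en-1-yl (2E,4E)-6,6-dimethoxyhexa-2,4-dienoate
Product: 13 prop-2-en-1-yl (2E,4E)-6-oxohexa-2,4-dienoate
Conditions: Amberlyst-15, acetone–H2O, rt
Reagents that add atoms: water O
Why: Mild acid-catalysed acetal hydrolysis frees the aldehyde without affecting the allyl ester or the E,E-diene.

Step 8
Reactants: 9 (2S,4E,6E)-2-hydroperoxy-2,4-dimethyl-8-phenylocta-4,6-dien-1-ol; 13 prop-2-en-1-yl (2E,4E)-6-oxohexa-2,4-dienoate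
Product: 14 prop-2-en-1-yl (2E,4S)-4-{[(2S,4E,6E)-1-hydroxy-2,4-dimethyl-8-phenylocta-4,6-dien-2-yl]peroxy}-6-oxohex-2-enoate
Conditions: (S)-α,α-bis[3,5-bis(trifluoromethyl)phenyl]prolinol trimethylsilyl ether (20 mol%), PhCO2H (20 mol%), toluene, −20 °C
Reagents that add atoms: none
Why: Organocatalytic enantioselective oxa-Michael addition of a tertiary hydroperoxide to an enal through its iminium ion, in which the diarylsilyloxymethyl group shields one face of the E-iminium so that by the usual steric model the S-configured catalyst should deliver the peroxide oxygen to the β-carbon with the 3S sense (catalyst control, C6 being remote), the δ-carbon being unreactive because it is α to the ester.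

Step 9
Reactants: 14 prop-2-en-1-yl (2E,4S)-4-{[(2S,4E,6E)-1-hydroxy-2,4-dimethyl-8-phenylocta-4,6-dien-2-yl]peroxy}-6-oxohex-2-enoate
Product: 16 1-methyl 6-prop-2-en-1-yl (3S,4E)-3-{[(2S,4E,6E)-1-hydroxy-2,4-dimethyl-8-phenylocta-4,6-dien-2-yl]peroxy}hex-4-enedioate, via carboxylic acid 15 (not isolated)
Conditions: NaClO2, NaH2PO4, 2-methyl-2-butene, t-BuOH–H2O, 0 °C; then TMSCHN2, toluene–MeOH, 0 °C
Reagents that add atoms: sodium chlorite [Na+].[O-]Cl=O; (trimethylsilyl)diazomethane C[Si](C)(C)C=[N+]=[N-]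
Why: Pinnick oxidation converts the aldehyde to the acid under buffered conditions that neither epimerise C3 nor attack the alkenes (hypochlorite is scavenged), and (trimethylsilyl)diazomethane methylates the acid under neutral conditions.

Step 10
Reactants: 16 1-methyl 6-prop-2-en-1-yl (3S,4E)-3-{[(2S,4E,6E)-1-hydroxy-2,4-dimethyl-8-phenylocta-4,6-dien-2-yl]peroxy}hex-4-enedioate
Product: 18 1-methyl 6-prop-2-en-1-yl (3S,4E)-3-{[(2S,4E,6E)-1-iodo-2,4-dimethyl-8-phenylocta-4,6-dien-2-yl]peroxy}hex-4-enedioate, via primary triflate 17 (not isolated)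
Conditions: Tf2O, 2,6-lutidine, CH2Cl2, −78 °C; then Bu4NI, −78 °C to rt
Reagents that add atoms: tetrabutylammonium iodide CCCC[N+](CCCC)(CCCC)CCCC.[I-]
Why: Triflation of the primary alcohol and SN2 displacement by iodide, which a triflate allows even at a neopentyl-type carbon, should give the radical precursor without basic or reducing conditions.

Step 11
Reactants: 18 1-methyl 6-prop-2-en-1-yl (3S,4E)-3-{[(2S,4E,6E)-1-iodo-2,4-dimethyl-8-phenylocta-4,6-dien-2-yl]peroxy}hex-4-enedioate
Product: 19 methyl 2-[(3S,4S,6R)-6-methyl-6-[(2E,4E)-2-methyl-6-phenylhexa-2,4-dien-1-yl]-4-[2-oxo-2-(prop-2-en-1-yloxy)ethyl]-1,2-dioxan-3-yl]acetate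
Conditions: Bu3SnH (1.2 equiv, syringe pump), Et3B (cat.), air, toluene, high dilution, −20 to 0 °C
Reagents that add atoms: none
Why: Proposed new method: Bu3Sn• abstracts iodine from 18 and the primary C5 radical adds to C4, the β-carbon of the E-acrylate, after which the α-ester radical takes hydrogen from Bu3SnH; the closest known reaction type is the tin hydride 6-exo cyclisation of alkyl iodides onto acrylates, and carbon radicals β to an O–O bond are known to cyclise onto activated alkenes in the serial peroxyl radical cyclisations that give prostaglandin-type bicyclic endoperoxides. The 1,2-dioxane ring is closed in the 6-exo-trig mode. The new C4 stereocentre is controlled by C3: in the chair transition state the CH2CO2Me group on C3, the acrylate on C4 and the dienyl chain on C6 are equatorial and the C6 methyl is axial, which should give the 3,4-trans product. The step needs cyclisation to outrun γ-scission of the β-peroxyalkyl radical (epoxide plus alkoxyl radical), 1,5-hydrogen transfer from C3–H and direct reduction. The acrylate acceptor (far more reactive toward an alkyl radical than a plain vinyl group), the geminal substitution at C6 and slow addition of the hydride at low temperature are what should secure it.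

Step 12
Reactants: 19 methyl 2-[(3S,4S,6R)-6-methyl-6-[(2E,4E)-2-methyl-6-phenylhexa-2,4-dien-1-yl]-4-[2-oxo-2-(prop-2-en-1-yloxy)ethyl]-1,2-dioxan-3-yl]acetate
Product: 20 2-[(3S,4S,6R)-3-(2-methoxy-2-oxoethyl)-6-methyl-6-[(2E,4E)-2-methyl-6-phenylhexa-2,4-dien-1-yl]-1,2-dioxan-4-yl]acetic acid
Conditions: Pd(PPh3)4 (cat.), morpholine, THF, rt
Reagents that add atoms: none
Why: Tsuji–Trost deallylation, in which zerovalent palladium ionises the allyl ester and morpholine traps the allyl fragment, should free the C4 acetic acid while the methyl ester, the diene and the dialkyl peroxide are left alone.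

Step 13
Reactants: 20 2-[(3S,4S,6R)-3-(2-methoxy-2-oxoethyl)-6-methyl-6-[(2E,4E)-2-methyl-6-phenylhexa-2,4-dien-1-yl]-1,2-dioxan-4-yl]acetic acid
Product: 22 methyl 2-[(3S,4R,6R)-4,6-dimethyl-6-[(2E,4E)-2-methyl-6-phenylhexa-2,4-dien-1-yl]-1,2-dioxan-3-yl]acetate, via Barton ester 21 (not isolated)
Conditions: N-hydroxypyridine-2-thione, DCC, CH2Cl2, 0 °C, dark; then t-BuSH, hν (tungsten lamp), rt
Reagents that add atoms: none
Why: Barton reductive decarboxylation: the thiohydroxamate ester fragments under visible light to CO2 and a primary radical on the C4 substituent, which is γ and not β to the peroxide and should be reduced by the thiol to the C4 methyl group without touching a stereocentre.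

**Compound list**

1 | (S)-2-methylglycidol | C[C@@]1(CO1)CO | starting material
2 | (R)-2-methylpent-4-yne-1,2-diol | C[C@@](O)(CC#C)CO | intermediate
3 | (E)-alkenyl(dimethyl)alane of 2 as its bis(dimethylaluminium) alkoxide | C[C@@](O[Al](C)C)(C/C(C)=C/[Al](C)C)CO[Al](C)C | intermediate
4 | (2R,4E)-5-iodo-2,4-dimethylpent-4-ene-1,2-diol | C[C@@](O)(C/C(C)=C/I)CO | intermediate
5 | [(E)-3-phenylprop-1-en-1-yl]boronic acid | OB(O)/C=C/Cc1ccccc1 | starting material
6 | (2R,4E,6E)-2,4-dimethyl-8-phenylocta-4,6-diene-1,2-diol | C[C@@](O)(C/C(C)=C/C=C/Cc1ccccc1)CO | intermediate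
7 | (2R,4E,6E)-2-hydroxy-2,4-dimethyl-8-phenylocta-4,6-dien-1-yl 4-methylbenzenesulfonate | C[C@@](O)(C/C(C)=C/C=C/Cc1ccccc1)COS(=O)(=O)c1ccc(C)cc1 | intermediate
8 | (R)-2-methyl-2-[(2E,4E)-2-methyl-6-phenylhexa-2,4-dien-1-yl]oxirane | C[C@@]1(C/C(C)=C/C=C/Cc2ccccc2)CO1 | intermediate
9 | (2S,4E,6E)-2-hydroperoxy-2,4-dimethyl-8-phenylocta-4,6-dien-1-ol | OO[C@@](C)(C/C(C)=C/C=C/Cc1ccccc1)CO | intermediate
10 | (E)-4,4-dimethoxybut-2-enal | COC(OC)/C=C/C=O | starting material
11 | prop-2-en-1-yl (triphenylphosphoranylidene)acetate | C=CCOC(=O)C=P(c1ccccc1)(c1ccccc1)c1ccccc1 | starting material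
12 | prop-2-en-1-yl (2E,4E)-6,6-dimethoxyhexa-2,4-dienoate | COC(OC)/C=C/C=C/C(=O)OCC=C | intermediate
13 | prop-2-en-1-yl (2E,4E)-6-oxohexa-2,4-dienoate | O=C/C=C/C=C/C(=O)OCC=C | intermediate
14 | prop-2-en-1-yl (2E,4S)-4-{[(2S,4E,6E)-1-hydroxy-2,4-dimethyl-8-phenylocta-4,6-dien-2-yl]peroxy}-6-oxohex-2-enoate | O=CC[C@@H](/C=C/C(=O)OCC=C)OO[C@@](C)(C/C(C)=C/C=C/Cc1ccccc1)CO | intermediate
15 | (3S,4E)-3-{[(2S,4E,6E)-1-hydroxy-2,4-dimethyl-8-phenylocta-4,6-dien-2-yl]peroxy}-6-oxo-6-(prop-2-en-1-yloxy)hex-4-enoic acid | OC(=O)C[C@@H](/C=C/C(=O)OCC=C)OO[C@@](C)(C/C(C)=C/C=C/Cc1ccccc1)CO | intermediate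
16 | 1-methyl 6-prop-2-en-1-yl (3S,4E)-3-{[(2S,4E,6E)-1-hydroxy-2,4-dimethyl-8-phenylocta-4,6-dien-2-yl]peroxy}hex-4-enedioate | COC(=O)C[C@@H](/C=C/C(=O)OCC=C)OO[C@@](C)(C/C(C)=C/C=C/Cc1ccccc1)CO | intermediate
17 | 1-methyl 6-prop-2-en-1-yl (3S,4E)-3-{[(2S,4E,6E)-2,4-dimethyl-8-phenyl-1-(trifluoromethylsulfonyloxy)octa-4,6-dien-2-yl]peroxy}hex-4-enedioate | COC(=O)C[C@@H](/C=C/C(=O)OCC=C)OO[C@@](C)(C/C(C)=C/C=C/Cc1ccccc1)COS(=O)(=O)C(F)(F)F | intermediate
18 | 1-methyl 6-prop-2-en-1-yl (3S,4E)-3-{[(2S,4E,6E)-1-iodo-2,4-dimethyl-8-phenylocta-4,6-dien-2-yl]peroxy}hex-4-enedioate | COC(=O)C[C@@H](/C=C/C(=O)OCC=C)OO[C@@](C)(C/C(C)=C/C=C/Cc1ccccc1)CI | intermediate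
19 | methyl 2-[(3S,4S,6R)-6-methyl-6-[(2E,4E)-2-methyl-6-phenylhexa-2,4-dien-1-yl]-4-[2-oxo-2-(prop-2-en-1-yloxy)ethyl]-1,2-dioxan-3-yl]acetate | COC(=O)C[C@@H]1OO[C@@](C)(C/C(C)=C/C=C/Cc2ccccc2)C[C@H]1CC(=O)OCC=C | intermediate
20 | 2-[(3S,4S,6R)-3-(2-methoxy-2-oxoethyl)-6-methyl-6-[(2E,4E)-2-methyl-6-phenylhexa-2,4-dien-1-yl]-1,2-dioxan-4-yl]acetic acid | COC(=O)C[C@@H]1OO[C@@](C)(C/C(C)=C/C=C/Cc2ccccc2)C[C@H]1CC(=O)O | intermediate
21 | 2-thioxopyridin-1(2H)-yl ester of 20 (Barton ester) | COC(=O)C[C@@H]1OO[C@@](C)(C/C(C)=C/C=C/Cc2ccccc2)C[C@H]1CC(=O)On1ccccc1=S | intermediate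
22 | methyl 2-[(3S,4R,6R)-4,6-dimethyl-6-[(2E,4E)-2-methyl-6-phenylhexa-2,4-dien-1-yl]-1,2-dioxan-3-yl]acetate | COC(=O)C[C@@H]1OO[C@@](C)(C/C(C)=C/C=C/Cc2ccccc2)C[C@H]1C | target

**Totals.** Total step count: 13. Longest linear sequence: 11 steps (steps 1 to 5 and 8 to 13).

**Steps most likely to fail**

Step 11, the step that goes beyond known chemistry. The C5 radical may fragment by γ-scission to an epoxide and an alkoxyl radical, shift a hydrogen from C3, or be reduced before it closes the ring. The fallback makes the C4–C5 bond by ring-closing metathesis, which passes through no radical or anion beside the peroxide. It sets out from 4, because the finished diene would undergo competing metathesis with the C5 vinyl group, and comes back at 22.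
- Ring closure of 4 as in step 4 should give (R)-2-[(2E)-3-iodo-2-methylprop-2-en-1-yl]-2-methyloxirane F1.
- Perhydrolysis as in step 5 should give (2S,4E)-2-hydroperoxy-5-iodo-2,4-dimethylpent-4-en-1-ol F2.
- Addition of F2 to (E)-4-methylpenta-2,4-dienal under the catalyst of step 8 should give (3S)-3-{[(2S,4E)-1-hydroxy-5-iodo-2,4-dimethylpent-4-en-2-yl]peroxy}-4-methylpent-4-enal F3.
- Chlorite oxidation and methylation as in step 9 should give methyl (3S)-3-{[(2S,4E)-1-hydroxy-5-iodo-2,4-dimethylpent-4-en-2-yl]peroxy}-4-methylpent-4-enoate F4.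
- Dess–Martin oxidation of the primary alcohol should give methyl (3S)-3-{[(2S,4E)-5-iodo-2,4-dimethyl-1-oxopent-4-en-2-yl]peroxy}-4-methylpent-4-enoate F5.
- Wittig methylenation with Ph3P=CH2 should give methyl (3S)-3-{[(3S,5E)-6-iodo-3,5-dimethylhexa-1,5-dien-3-yl]peroxy}-4-methylpent-4-enoate F6.
- Second-generation Grubbs catalyst, RuCl2(H2IMes)(PCy3)(=CHPh), should close C4=C5 to methyl 2-[(3S,6S)-6-[(2E)-3-iodo-2-methylprop-2-en-1-yl]-4,6-dimethyl-3,6-dihydro-1,2-dioxin-3-yl]acetate F7.
- Diimide from KO2CN=NCO2K and acetic acid should reduce the ring alkene to methyl 2-[(3S,4R,6R)-6-[(2E)-3-iodo-2-methylprop-2-en-1-yl]-4,6-dimethyl-1,2-dioxan-3-yl]acetate F8. Facial control in this reduction is expected to be weak, so the C4 epimers would have to be separated.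
- Suzuki coupling of F8 with 5 as in step 3 should give 22.

Step 8. The hindered, hydroxylated hydroperoxide may turn over poorly. The intermediate enamine may attack the O–O bond and epoxidise the enal with loss of the alkoxide. The addition may also reverse, or the amine may trigger base-induced fragmentation at the activated C3–H. The fallback reverses the roles of the two fragments; it sets out from 13 and 8 and comes back at 16.
- 2-Methoxypropan-2-yl hydroperoxide, a small tertiary hydroperoxide, is added to 13 under the same catalyst to give prop-2-en-1-yl (2E,4S)-4-[(2-methoxypropan-2-yl)peroxy]-6-oxohex-2-enoate F9.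
- Oxidation and methylation as in step 9 should give 1-methyl 6-prop-2-en-1-yl (3S,4E)-3-[(2-methoxypropan-2-yl)peroxy]hex-4-enedioate F10.
- Aqueous acetic acid removes the peroxyketal to give 1-methyl 6-prop-2-en-1-yl (3S,4E)-3-hydroperoxyhex-4-enedioate F11.
- F11 opens epoxide 8 at the tertiary carbon with inversion under H3PMo12O40 catalysis, which should give 16.

Step 10. Substitution at the neopentyl-type carbon may be slow, so that the triflate instead ionises with participation of the neighbouring peroxy oxygen (1,2-shift of the peroxide) or eliminates. The fallback generates the same C5 radical by C–O homolysis, so no substitution at C5 is needed. It sets out from 16 and comes back at 19.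
- 1,1'-Thiocarbonyldiimidazole converts 16 into 1-methyl 6-prop-2-en-1-yl (3S,4E)-3-{[(2S,4E,6E)-1-(imidazole-1-carbothioyloxy)-2,4-dimethyl-8-phenylocta-4,6-dien-2-yl]peroxy}hex-4-enedioate F12.
- Bu3SnH and AIBN in benzene at 80 °C (Barton–McCombie fragmentation, slow addition) should then give 19 directly.

**Further compounds**

F1 | step 11 | (R)-2-[(2E)-3-iodo-2-methylprop-2-en-1-yl]-2-methyloxirane | C[C@@]1(C/C(C)=C/I)CO1
F2 | step 11 | (2S,4E)-2-hydroperoxy-5-iodo-2,4-dimethylpent-4-en-1-ol | OO[C@@](C)(C/C(C)=C/I)CO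
F3 | step 11 | (3S)-3-{[(2S,4E)-1-hydroxy-5-iodo-2,4-dimethylpent-4-en-2-yl]peroxy}-4-methylpent-4-enal | O=CC[C@@H](C(C)=C)OO[C@@](C)(C/C(C)=C/I)CO
F4 | step 11 | methyl (3S)-3-{[(2S,4E)-1-hydroxy-5-iodo-2,4-dimethylpent-4-en-2-yl]peroxy}-4-methylpent-4-enoate | COC(=O)C[C@@H](C(C)=C)OO[C@@](C)(C/C(C)=C/I)CO
F5 | step 11 | methyl (3S)-3-{[(2S,4E)-5-iodo-2,4-dimethyl-1-oxopent-4-en-2-yl]peroxy}-4-methylpent-4-enoate | COC(=O)C[C@@H](C(C)=C)OO[C@@](C)(C/C(C)=C/I)C=O
F6 | step 11 | methyl (3S)-3-{[(3S,5E)-6-iodo-3,5-dimethylhexa-1,5-dien-3-yl]peroxy}-4-methylpent-4-enoate | COC(=O)C[C@@H](C(C)=C)OO[C@@](C)(C/C(C)=C/I)C=C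
F7 | step 11 | methyl 2-[(3S,6S)-6-[(2E)-3-iodo-2-methylprop-2-en-1-yl]-4,6-dimethyl-3,6-dihydro-1,2-dioxin-3-yl]acetate | COC(=O)C[C@@H]1OO[C@@](C)(C/C(C)=C/I)C=C1C
F8 | step 11 | methyl 2-[(3S,4R,6R)-6-[(2E)-3-iodo-2-methylprop-2-en-1-yl]-4,6-dimethyl-1,2-dioxan-3-yl]acetate | COC(=O)C[C@@H]1OO[C@@](C)(C/C(C)=C/I)C[C@H]1C
F9 | step 8 | prop-2-en-1-yl (2E,4S)-4-[(2-methoxypropan-2-yl)peroxy]-6-oxohex-2-enoate | O=CC[C@@H](/C=C/C(=O)OCC=C)OOC(C)(C)OC
F10 | step 8 | 1-methyl 6-prop-2-en-1-yl (3S,4E)-3-[(2-methoxypropan-2-yl)peroxy]hex-4-enedioate | COC(=O)C[C@@H](/C=C/C(=O)OCC=C)OOC(C)(C)OC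
F11 | step 8 | 1-methyl 6-prop-2-en-1-yl (3S,4E)-3-hydroperoxyhex-4-enedioate | COC(=O)C[C@@H](/C=C/C(=O)OCC=C)OO
F12 | step 10 | 1-methyl 6-prop-2-en-1-yl (3S,4E)-3-{[(2S,4E,6E)-1-(imidazole-1-carbothioyloxy)-2,4-dimethyl-8-phenylocta-4,6-dien-2-yl]peroxy}hex-4-enedioate | COC(=O)C[C@@H](/C=C/C(=O)OCC=C)OO[C@@](C)(C/C(C)=C/C=C/Cc1ccccc1)COC(=S)n1ccnc1
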